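The numbers in the tables were computed for substances that don't exist.

Start from the leftover: at 4.00 h the zeta run had 42.0% of its charge outside target, and the delta run, on a larger charge, had more, 51.0%.

| flask | substrate | remark | time |
|---|---|---|---|
| alpha | 10 mM | run made earlier |  |
| zeta | 14 mM | run made earlier |  |
| delta | 22 mM | run made earlier |  |
| autumn | 10 mM | everything together in a closed stirred flask, run for 4.0 h | 4.0 h |
| dusk | 10 mM | a single well-mixed tank run continuously and read at steady state, 4.0 h in it on average |  |

- alpha (time / h: target / %): 0.167: 1; 0.500: 11; 0.833: 23; 1.33: 37; 2.00: 49; 2.50: 52
- zeta (time / h: target / %): 0.250: 6; 0.833: 23; 1.33: 32; 2.00: 48; 3.00: 56; 4.00: 58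
- delta (time / h: target / %): 0.333: 5; 0.500: 11; 0.833: 17; 1.33: 31; 2.50: 43; 4.00: 49

(readings scatter by 1.5 percentage points)

- the stated concentrations are those of everything mixed, before any reaction; amounts are the same in each set-up
- the analysis behind the earlier runs scatters by 1.5 percentage points, standard deviation
- the earlier runs were made in a closed, stirred flask

- the set-up with the highest amount of target at the outlet or at the end, in percent of the substrate put in ("none" if the first two lie within 2 percentage points) (autumn / dusk / none)
- amount of target at the outlet or at the end, in percent of the substrate put in, autumn
- amount of target at the outlet or at the end, in percent of the substrate put in, dusk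

*What can you do with those two readings without integrating anything?*

Solve the two ends and join them. I assume that on a thin charge the yield stands at a ceiling, and that on a rich charge it falls in inverse proportion to the charge. The simple join makes the inverse of the yield a straight line in the charge. The two readings then give the crossover charge 29.6 mM, the charge at which the yield is half its ceiling, and a ceiling of 85.5%.

*And autumn?*

Autumn holds a third of the crossover charge and is read at the same time as those two readings, so the line gives 63.9%. Each reading carries a scatter of 1.5 percentage points.

*What does the forecast say?*

It gives 60% for autumn (55% to 65%), 50% for dusk (43% to 56%), and autumn as the best. Of the tank it says: “The low tank concentration improves selectivity, perhaps to 70%, giving about 50%.”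

*That "perhaps" is the weak spot. Grant the tank your whole ceiling.*

Then the forecast's two stages of 6/7 give 62.8%, less than my autumn figure but within the margin of 2 points. So I keep the forecast's dusk figure as a judgement and commit to autumn, with "none" as the danger.

The flask gives 61.8% for autumn and 51.8% for dusk, so autumn leads and the forecast stands on all three.

    substrate → intermediate A (k = 0.802 h⁻¹)
    substrate ⇌ intermediate B (K = 42.0, k = 0.0308 h⁻¹)
    intermediate A → target (k = 1.92 h⁻¹)
    intermediate A → intermediate C (k = 0.345 h⁻¹)
    intermediate C → side product (k = 0.585 h⁻¹)
    intermediate C ⇌ intermediate D (K = 46.0, k = 0.246 h⁻¹)
    2 substrate → self-condensation product (k = 23.3 M⁻¹ h⁻¹)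

At the start of autumn, substrate goes to intermediate A 1.72 times as fast as into self-condensation product, and at 4.00 h that ratio is 74, while self-condensation product holds 20.1% of the charge at 2.00 h and 20.6% at 4.00 h. The crossover charge gave 63.9% against the 61.8% of autumn, and for the neighbour flask charged with 25 mM it gives 46.3%, where that flask itself gives 49.1%.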